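**Retrosynthetic overview**
1. Target ⇐ desilylation ⇐ ring-closing metathesis at C1=C10 (Z), which closes the ten-membered carbocycle last.
2. C8 ester ⇐ Mitsunobu coupling (inversion, 8S → 8R) of the open-chain carbinol with silyl-protected (E)-4-hydroxytiglic acid.
3. C7–C8 bond ⇐ zinc Barbier allylation of 3-methylbut-3-enal with a (5S)-3-(bromomethyl)butenolide; this sets C7 and C8 and unveils the α-methylene lactone.
4. Bromobutenolide ⇐ metathesis of a 2-(bromomethyl)acrylate ⇐ threo epoxy alcohol ⇐ hydroxyl-directed epoxidation of an (S)-divinyl carbinol (Sharpless kinetic resolution) ⇐ geranyl acetate.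
5. Ring order: epoxide, then butenolide, then ten-membered ring.

Assumption: germacrane numbering is used for positions (C4/C5 epoxide, C6/C7 lactone carbons, C8 ester carbon, C1=C10 ring alkene); the SMILES is read as 4R,5R,6S,7R,8R, 1(10)Z, side chain 2E.

**Route**

Step 1
Reactants: 1 geranyl acetate
Product: 2 (2E)-5-(3,3-dimethyloxiran-2-yl)-3-methylpent-2-en-1-yl acetate (racemic)
Conditions: mCPBA (1.0 equiv), CH2Cl2, 0 °C
Reagents that add atoms: m-chloroperoxybenzoic acid, O=C(OO)c1cccc(Cl)c1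
Why: Prilezhaev epoxidation goes to the electron-rich remote trisubstituted alkene because the 2,3-alkene is deactivated by the allylic acetate; the new centre is racemic and is destroyed in step 2.

Step 2
Reactants: 2 (2E)-5-(3,3-dimethyloxiran-2-yl)-3-methylpent-2-en-1-yl acetate
Product: 4 (2E)-3-methyl-6-oxohex-2-en-1-yl acetate, via 6,7-glycol 3 (not isolated)
Conditions: HIO4·2H2O, THF/Et2O, 0 °C
Reagents that add atoms: none
Why: Acidic hydration of the epoxide at its tertiary carbon followed by Malaprade glycol cleavage gives the aldehyde (which keeps the former epoxide oxygen) and leaves the E-trisubstituted alkene untouched.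

Step 3
Reactants: 4 (2E)-3-methyl-6-oxohex-2-en-1-yl acetate
Product: 5 (2E)-3-methylhepta-2,6-dien-1-yl acetate
Conditions: Ph3PCH3Br, KN(SiMe3)2, THF, 0 °C; then 4, −78 → 0 °C
Reagents that add atoms: methyltriphenylphosphonium bromide, C[P+](c1ccccc1)(c1ccccc1)c1ccccc1.[Br-]
Why: Wittig methylenation, in which the aldehyde reacts far faster than the acetate with one equivalent of the non-stabilised ylide at low temperature.

Step 4
Reactants: 5 (2E)-3-methylhepta-2,6-dien-1-yl acetate
Product: 6 (2E)-3-methylhepta-2,6-dien-1-ol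
Conditions: K2CO3 (cat.), MeOH, rt
Reagents that add atoms: none
Why: Base-catalysed transesterification (methanolysis) removes the acetate without touching the alkenes.

Step 5
Reactants: 6 (2E)-3-methylhepta-2,6-dien-1-ol
Product: 7 (2E)-3-methylhepta-2,6-dienal
Conditions: MnO2, CH2Cl2, rt
Reagents that add atoms: none
Why: Selective allylic alcohol oxidation that is known to preserve the E geometry of geraniol-type substrates.

Step 6
Reactants: 7 (2E)-3-methylhepta-2,6-dienal
Product: 8 (4E)-5-methylnona-1,4,8-trien-3-ol (racemic)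
Conditions: CH2=CHMgBr, THF, −78 °C; aq. NH4Cl
Reagents that add atoms: vinylmagnesium bromide, C=C[Mg]Br
Why: Grignard 1,2-addition to the β,β-disubstituted enal gives the racemic divinyl carbinol.

Step 7
Reactants: 8 (4E)-5-methylnona-1,4,8-trien-3-ol (racemic)
Product: 9 (3S,4E)-5-methylnona-1,4,8-trien-3-ol
Conditions: Ti(OiPr)4 (10 mol%), D-(−)-DIPT (15 mol%), t-BuOOH (0.6 equiv), 4 Å MS, CH2Cl2, −20 °C, to about 60% conversion
Reagents that add atoms: none
Why: Sharpless kinetic resolution, in which D-(−)-DIPT epoxidises the trisubstituted alkene of the (3R)-enantiomer much faster, so the unreacted (3S)-alcohol carrying the future C6 configuration is recovered in high ee.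

Step 8
Reactants: 9 (3S,4E)-5-methylnona-1,4,8-trien-3-ol
Product: 10 (1S)-1-[(2R,3R)-3-(but-3-en-1-yl)-3-methyloxiran-2-yl]prop-2-en-1-ol
Conditions: mCPBA, NaHCO3, CH2Cl2, 0 °C
Reagents that add atoms: m-chloroperoxybenzoic acid, O=C(OO)c1cccc(Cl)c1
Why: Hydroxyl-directed (Henbest-type) peracid epoxidation of the most nucleophilic alkene, where allylic 1,3-strain with the cis methyl group fixes the carbinol conformation and delivers oxygen to give the threo epoxy alcohol, setting C4 and C5 as R,R.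

Step 9
Reactants: 10 (1S)-1-[(2R,3R)-3-(but-3-en-1-yl)-3-methyloxiran-2-yl]prop-2-en-1-ol; 11 2-(bromomethyl)prop-2-enoic acid
Product: 12 (1S)-1-[(2R,3R)-3-(but-3-en-1-yl)-3-methyloxiran-2-yl]prop-2-en-1-yl 2-(bromomethyl)prop-2-enoate
Conditions: DCC, DMAP (5 mol%), CH2Cl2, 0 °C
Reagents that add atoms: none
Why: Steglich esterification acylates the secondary alcohol with retention under near-neutral conditions that spare the epoxide and the allylic bromide.

Step 10
Reactants: 12 (1S)-1-[(2R,3R)-3-(but-3-en-1-yl)-3-methyloxiran-2-yl]prop-2-en-1-yl 2-(bromomethyl)prop-2-enoate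
Product: 13 (5S)-3-(bromomethyl)-5-[(2R,3R)-3-(but-3-en-1-yl)-3-methyloxiran-2-yl]furan-2(5H)-one
Conditions: second-generation Grubbs catalyst RuCl2(=CHPh)(H2IMes)(PCy3) (5 mol%), CH2Cl2 (5 mM), 40 °C
Reagents that add atoms: none
Why: Ring-closing metathesis of the vinyl group onto the acrylate gives the five-membered butenolide, while closure through the butenyl alkene is blocked because it would need a seven-membered ring spanning the trans epoxide.

Step 11
Reactants: 14 3-methylbut-3-en-1-ol
Product: 15 3-methylbut-3-enal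
Conditions: Dess–Martin periodinane, pyridine, CH2Cl2, 0 °C; solution used at once
Reagents that add atoms: none
Why: Buffered Dess–Martin oxidation gives the β,γ-unsaturated aldehyde without isomerisation to the conjugated enal.

Step 12
Reactants: 13 (5S)-3-(bromomethyl)-5-[(2R,3R)-3-(but-3-en-1-yl)-3-methyloxiran-2-yl]furan-2(5H)-one; 15 3-methylbut-3-enal
Product: 17 (4R,5S)-5-[(2R,3R)-3-(but-3-en-1-yl)-3-methyloxiran-2-yl]-4-[(1S)-1-hydroxy-3-methylbut-3-en-1-yl]-3-methylideneoxolan-2-one, via allylzinc bromide 16 (not isolated)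
Conditions: Zn dust, THF/sat. aq. NH4Cl, 0 °C → rt, 15 in excess
Reagents that add atoms: none
Why: Zinc Barbier allylation through a closed Zimmerman–Traxler chair, in which the allylzinc attacks through its ring carbon on the face anti to the C6 substituent (6,7-trans, C7 R) with the aldehyde chain equatorial, giving the 7,8-anti (8S) carbinol and the exocyclic methylene.

Step 13
Reactants: 18 (tert-butyldimethylsilyloxy)acetaldehyde; 19 ethyl 2-(triphenylphosphoranylidene)propanoate
Product: 20 ethyl (2E)-4-[(tert-butyldimethylsilyl)oxy]-2-methylbut-2-enoate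
Conditions: CH2Cl2, rt
Reagents that add atoms: none
Why: Wittig olefination with a stabilised ylide is strongly E-selective, placing the ester trans to the silyloxymethyl group.

Step 14
Reactants: 20 ethyl (2E)-4-[(tert-butyldimethylsilyl)oxy]-2-methylbut-2-enoate
Product: 21 (2E)-4-[(tert-butyldimethylsilyl)oxy]-2-methylbut-2-enoic acid
Conditions: LiOH, THF/MeOH/H2O, rt; then 1 M HCl to pH 4, 0 °C
Reagents that add atoms: lithium hydroxide, [Li+].[OH-]
Why: Saponification of the ethyl ester, which the primary silyl ether survives under mild base and brief cold acidification.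

Step 15
Reactants: 17 (4R,5S)-5-[(2R,3R)-3-(but-3-en-1-yl)-3-methyloxiran-2-yl]-4-[(1S)-1-hydroxy-3-methylbut-3-en-1-yl]-3-methylideneoxolan-2-one; 21 (2E)-4-[(tert-butyldimethylsilyl)oxy]-2-methylbut-2-enoic acid
Product: 22 (1R)-1-[(2S,3R)-2-[(2R,3R)-3-(but-3-en-1-yl)-3-methyloxiran-2-yl]-4-methylidene-5-oxooxolan-3-yl]-3-methylbut-3-en-1-yl (2E)-4-[(tert-butyldimethylsilyl)oxy]-2-methylbut-2-enoate
Conditions: PPh3, DIAD (betaine pre-formed), THF, 0 °C → rt
Reagents that add atoms: none
Why: Mitsunobu esterification, in which the carboxylate displaces the oxyphosphonium group by SN2, so C8 is inverted from S to the required R as the side chain is attached.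

Step 16
Reactants: 22 (1R)-1-[(2S,3R)-2-[(2R,3R)-3-(but-3-en-1-yl)-3-methyloxiran-2-yl]-4-methylidene-5-oxooxolan-3-yl]-3-methylbut-3-en-1-yl (2E)-4-[(tert-butyldimethylsilyl)oxy]-2-methylbut-2-enoate
Product: 23 (4R,5R,6S,7R,8R,1(10)Z)-8-{[(2E)-4-(tert-butyldimethylsilyloxy)-2-methylbut-2-enoyl]oxy}-4,5-epoxygermacra-1(10),11(13)-dien-12,6-olide
Conditions: second-generation Grubbs catalyst RuCl2(=CHPh)(H2IMes)(PCy3) (15 mol%), toluene (1 mM), 80 °C
Reagents that add atoms: none
Why: Ring-closing metathesis of the terminal and 1,1-disubstituted alkenes at high dilution, where a trisubstituted alkene in a ten-membered ring closes with the ring carbons cis (the required 1(10)Z) and the electron-poor methylene lactone and tiglate do not react.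

Step 17
Reactants: 23 (4R,5R,6S,7R,8R,1(10)Z)-8-{[(2E)-4-(tert-butyldimethylsilyloxy)-2-methylbut-2-enoyl]oxy}-4,5-epoxygermacra-1(10),11(13)-dien-12,6-olide
Product: 24 (4R,5R,6S,7R,8R,1(10)Z)-4,5-epoxy-8-{[(2E)-4-hydroxy-2-methylbut-2-enoyl]oxy}germacra-1(10),11(13)-dien-12,6-olide (target)
Conditions: Bu4NF, AcOH (1:1), THF, 0 °C → rt
Reagents that add atoms: none
Why: Acetic acid-buffered fluoride desilylation frees the primary allylic alcohol under near-neutral conditions that spare the epoxide, the methylene lactone and the ester.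

**Compound list**
1 | geranyl acetate, (2E)-3,7-dimethylocta-2,6-dien-1-yl acetate | CC(=O)OC/C=C(\C)CCC=C(C)C | starting material
2 | (2E)-5-(3,3-dimethyloxiran-2-yl)-3-methylpent-2-en-1-yl acetate (racemic) | CC(=O)OC/C=C(\C)CCC1OC1(C)C | intermediate
3 | (2E)-6,7-dihydroxy-3,7-dimethyloct-2-en-1-yl acetate (racemic glycol, not isolated) | CC(=O)OC/C=C(\C)CCC(O)C(C)(C)O | intermediate
4 | (2E)-3-methyl-6-oxohex-2-en-1-yl acetate | CC(=O)OC/C=C(\C)CCC=O | intermediate
5 | (2E)-3-methylhepta-2,6-dien-1-yl acetate | CC(=O)OC/C=C(\C)CCC=C | intermediate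
6 | (2E)-3-methylhepta-2,6-dien-1-ol | OC/C=C(\C)CCC=C | intermediate
7 | (2E)-3-methylhepta-2,6-dienal | O=C/C=C(\C)CCC=C | intermediate
8 | (4E)-5-methylnona-1,4,8-trien-3-ol (racemic) | C=CC(O)/C=C(\C)CCC=C | intermediate
9 | (3S,4E)-5-methylnona-1,4,8-trien-3-ol | C=C[C@H](O)/C=C(\C)CCC=C | intermediate
10 | (1S)-1-[(2R,3R)-3-(but-3-en-1-yl)-3-methyloxiran-2-yl]prop-2-en-1-ol | C=C[C@H](O)[C@H]1O[C@]1(C)CCC=C | intermediate
11 | 2-(bromomethyl)prop-2-enoic acid | C=C(CBr)C(=O)O | starting material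
12 | (1S)-1-[(2R,3R)-3-(but-3-en-1-yl)-3-methyloxiran-2-yl]prop-2-en-1-yl 2-(bromomethyl)prop-2-enoate | C=C[C@H](OC(=O)C(=C)CBr)[C@H]1O[C@]1(C)CCC=C | intermediate
13 | (5S)-3-(bromomethyl)-5-[(2R,3R)-3-(but-3-en-1-yl)-3-methyloxiran-2-yl]furan-2(5H)-one | O=C1O[C@H]([C@H]2O[C@]2(C)CCC=C)C=C1CBr | intermediate
14 | 3-methylbut-3-en-1-ol | C=C(C)CCO | starting material
15 | 3-methylbut-3-enal | C=C(C)CC=O | intermediate
16 | {(5S)-5-[(2R,3R)-3-(but-3-en-1-yl)-3-methyloxiran-2-yl]-2-oxo-2,5-dihydrofuran-3-yl}methylzinc bromide (not isolated) | O=C1O[C@H]([C@H]2O[C@]2(C)CCC=C)C=C1C[Zn]Br | intermediate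
17 | (4R,5S)-5-[(2R,3R)-3-(but-3-en-1-yl)-3-methyloxiran-2-yl]-4-[(1S)-1-hydroxy-3-methylbut-3-en-1-yl]-3-methylideneoxolan-2-one | C=C1C(=O)O[C@H]([C@H]2O[C@]2(C)CCC=C)[C@H]1[C@@H](O)CC(C)=C | intermediate
18 | (tert-butyldimethylsilyloxy)acetaldehyde | O=CCO[Si](C)(C)C(C)(C)C | starting material
19 | ethyl 2-(triphenylphosphoranylidene)propanoate | CCOC(=O)C(C)=P(c1ccccc1)(c1ccccc1)c1ccccc1 | starting material
20 | ethyl (2E)-4-[(tert-butyldimethylsilyl)oxy]-2-methylbut-2-enoate | CCOC(=O)/C(C)=C/CO[Si](C)(C)C(C)(C)C | intermediate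
21 | (2E)-4-[(tert-butyldimethylsilyl)oxy]-2-methylbut-2-enoic acid | OC(=O)/C(C)=C/CO[Si](C)(C)C(C)(C)C | intermediate
22 | (1R)-1-[(2S,3R)-2-[(2R,3R)-3-(but-3-en-1-yl)-3-methyloxiran-2-yl]-4-methylidene-5-oxooxolan-3-yl]-3-methylbut-3-en-1-yl (2E)-4-[(tert-butyldimethylsilyl)oxy]-2-methylbut-2-enoate | C=C1C(=O)O[C@H]([C@H]2O[C@]2(C)CCC=C)[C@H]1[C@H](OC(=O)/C(C)=C/CO[Si](C)(C)C(C)(C)C)CC(C)=C | intermediate
23 | (4R,5R,6S,7R,8R,1(10)Z)-8-{[(2E)-4-(tert-butyldimethylsilyloxy)-2-methylbut-2-enoyl]oxy}-4,5-epoxygermacra-1(10),11(13)-dien-12,6-olide | C=C1C(=O)O[C@H]2[C@H]1[C@H](OC(=O)/C(C)=C/CO[Si](C)(C)C(C)(C)C)C/C(C)=C\CC[C@@]1(C)O[C@H]21 | intermediate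
24 | (4R,5R,6S,7R,8R,1(10)Z)-4,5-epoxy-8-{[(2E)-4-hydroxy-2-methylbut-2-enoyl]oxy}germacra-1(10),11(13)-dien-12,6-olide | C=C1C(=O)O[C@H]2[C@H]1[C@H](OC(=O)/C(C)=C/CO)C/C(C)=C\CC[C@@]1(C)O[C@H]21 | target

**Count and risks**
Total step count: 17. Longest linear sequence: 14 steps (1 → 24 through steps 1–10, 12, 15, 16, 17).

The three steps most likely to fail are step 16, step 15 and step 12.

Step 16 (closure of the strained ten-membered ring; oligomers are the likely outcome). The fallback closes the ring before the bulky acyl group is attached. It sets out from 17: ring-closing metathesis with the same catalyst at 1 mM in toluene gives (4R,5R,6S,7R,8S,1(10)Z)-4,5-epoxy-8-hydroxygermacra-1(10),11(13)-dien-12,6-olide F1. This macrocyclic alcohol is then esterified with 21 under Mitsunobu conditions (PPh3, DIAD) with inversion at C8, and the route is rejoined at 23.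

Step 15 (Mitsunobu inversion next to a branched carbon; elimination or no reaction is possible). The fallback replaces substitution by oxidation and reagent-controlled reduction. It sets out from 17: Dess–Martin oxidation gives (4S,5S)-5-[(2R,3R)-3-(but-3-en-1-yl)-3-methyloxiran-2-yl]-4-(3-methylbut-3-enoyl)-3-methylideneoxolan-2-one F2, which is used at once because its C7 hydrogen is acidic. Corey–Bakshi–Shibata reduction with (S)-2-methyl-CBS-oxazaborolidine and catecholborane at −78 °C gives (4R,5S)-5-[(2R,3R)-3-(but-3-en-1-yl)-3-methyloxiran-2-yl]-4-[(1R)-1-hydroxy-3-methylbut-3-en-1-yl]-3-methylideneoxolan-2-one F3. Carbodiimide esterification of this (8R)-alcohol with 21 (EDC, DMAP, retention) comes back to the route at 22. The same esterification with retention would be used if step 12 delivered the 8R epimer directly.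

Step 12 (zinc may open the bromolactone reductively, or the diastereomer ratio may be poor). The fallback separates metalation from addition. It sets out from 13: borylation with B2pin2 catalysed by Pd2(dba)3 gives (5S)-5-[(2R,3R)-3-(but-3-en-1-yl)-3-methyloxiran-2-yl]-3-[(4,4,5,5-tetramethyl-1,3,2-dioxaborolan-2-yl)methyl]furan-2(5H)-one F4. This isolable allylboronate adds to 15 on warming in toluene through the same closed chair transition state and, after aqueous work-up, comes back to the route at 17.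

**Further compounds**
F1 | step 16 | (4R,5R,6S,7R,8S,1(10)Z)-4,5-epoxy-8-hydroxygermacra-1(10),11(13)-dien-12,6-olide | C=C1C(=O)O[C@H]2[C@H]1[C@@H](O)C/C(C)=C\CC[C@@]1(C)O[C@H]21
F2 | step 15 | (4S,5S)-5-[(2R,3R)-3-(but-3-en-1-yl)-3-methyloxiran-2-yl]-4-(3-methylbut-3-enoyl)-3-methylideneoxolan-2-one | C=C1C(=O)O[C@H]([C@H]2O[C@]2(C)CCC=C)[C@H]1C(=O)CC(C)=C
F3 | step 15 | (4R,5S)-5-[(2R,3R)-3-(but-3-en-1-yl)-3-methyloxiran-2-yl]-4-[(1R)-1-hydroxy-3-methylbut-3-en-1-yl]-3-methylideneoxolan-2-one | C=C1C(=O)O[C@H]([C@H]2O[C@]2(C)CCC=C)[C@H]1[C@H](O)CC(C)=C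
F4 | step 12 | (5S)-5-[(2R,3R)-3-(but-3-en-1-yl)-3-methyloxiran-2-yl]-3-[(4,4,5,5-tetramethyl-1,3,2-dioxaborolan-2-yl)methyl]furan-2(5H)-one | O=C1O[C@H]([C@H]2O[C@]2(C)CCC=C)C=C1CB1OC(C)(C)C(C)(C)O1
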